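Remark on the chemistry: oxime 11 is drawn as the usual E isomer; its geometry has no bearing on the route, because chlorination and elimination to the nitrile oxide erase it.

## Analysis of the target

Target 21 is (2-hydroxy-4,6-dimethoxyphenyl)(7-hydroxy-2,2-dimethyl-2H-chromen-5-yl)methanone, a benzophenone. Ring A carries the ketone carbon on C1, a free hydroxyl on C2 and methoxyls on C4 and C6. Ring B is the benzo ring of a 2,2-dimethyl-2H-chromene, with the ketone on chromene C5, a hydroxyl on C7, the pyran oxygen on C8a and the pyran carbon C4 on C4a. The molecule has no stereocentre, and the C3=C4 double bond is held cis by the pyran ring, so no stereochemical relationship has to be set. The sensitive groups are the chromene double bond (it would not survive hydrogenation, electrophilic halogen or strong acid), the two free phenols, both electron-rich rings, and the C6 methoxyl next to the carbonyl, which chelating Lewis acids cleave. Three things make the synthesis hard: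

- The ketone carbon sits between two ortho oxygens on ring A and the pyran carbon on ring B, so the aryl–carbonyl bond to ring A is crowded.
- Of the three ring A oxygens, exactly the one next to the ketone must end up free.
- The pyran must fuse at the ring B carbon between the ketone-bearing and the oxygen-bearing carbons, not at the carbon between the two oxygens, although the two ring B oxygens start out equivalent.

The strategy rests on ring A C1 and C2: a carbon substituent and an oxygen on neighbouring ring atoms are what the carbon and oxygen ends of a nitrile oxide deliver across an aryne triple bond C1≡C2. The nitrogen that comes with them is removed afterwards. The 1,3,5-pattern of ring B maps onto 3,5-dihydroxybenzaldehyde 9, whose aldehyde carbon becomes the ketone carbon.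

## Retrosynthetic reasoning

**Pyran ring of 21.** The chromene alkene is the most fragile group, so it is made last. Cutting the C4–C4a bond and the O1–C2 bond leads, through allenylphenol 20, to aryl propargyl ether 19. The forward reaction is a thermal aryl propargyl ether Claisen rearrangement and ring closure. It has to deliver the side chain to the ring B carbon next to the ketone, which is para to the free hydroxyl and ortho to the acyl group, so both substituents steer toward it.

**Ether oxygen–tertiary carbon bond of 19.** Cutting this bond gives triol 17 and the five-carbon chloride 18. The two ring B hydroxyls of 17 are equivalent, so the forward step is only a question of mono- versus bis-alkylation. The ring A hydroxyl is tied up in a hydrogen bond to the ketone and should stay out of the reaction.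

**Ketone and ring A hydroxyl of 17.** The carbonyl is traced back to the N–H ketimine 16, with the ring B hydroxyls masked as methoxymethyl ethers. Re-joining the imine nitrogen to the ring A oxygen then gives benzisoxazole 15. What is gained is a neutral heteroaromatic ring that hides the ketone and exactly one hydroxyl, so that the ring A oxygens never need to be told apart by dealkylation. The forward reactions are a reductive N–O cleavage and an acid hydrolysis that also removes the acetals.

**Isoxazole ring of 15.** This is the strategic cut. Breaking the C3–C3a bond and the O1–C7a bond gives aryne 13 and nitrile oxide 14, which are generated from silyl triflate 8 and chloro-oxime 12. It is made here because it joins the two halves convergently and forms the crowded aryl–carbon bond at an unhindered triple-bond carbon. The forward cycloaddition must place oxygen on the aryne carbon remote from the neighbouring methoxyl and carbon on the one beside it.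

**Silyl triflate 8.** The O–S bond and the C–Si bond are cut in turn, through phenol 7 and silyl carbamate 6, back to carbamate 2 and phenol 1. The carbamate directs metalation to the carbon between itself and a methoxyl. Both such carbons of the symmetric ring are equivalent, so one silyl arene results.

**Chloro-oxime 12.** The C–Cl bond, the C=N bond and the two acetal C–O bonds are cut through oxime 11 and aldehyde 10 back to aldehyde 9. These are functional-group changes only, on a symmetric ring.

## Alternatives that were turned down

**Alternative 1:** Ring B is grown on a finished aryl ketone instead of being bought as an arene.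

- Disconnection: ring B bonds C5–C6 and C7–C8 (chromene numbering) are cut, leading to the alkylidene acetoacetate A1, which carries the 2,4,6-trimethoxybenzoyl group on its alkylidene carbon, and dimethyl propanedioate A2.
- Forward key step: base-mediated conjugate addition of A2 to that alkylidene carbon, then Claisen condensation of the acetyl methyl group onto one malonate ester, closing the cyclohexane-1,3-dione A3.
- For: the crowded aryl–carbonyl bond exists from the outset, made by acylation of a symmetric arene. The 1,3-dioxygenation of ring B relative to the acyl carbon follows from connectivity. The reagents are cheap.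
- Against: A3 is far from 21. Two esters must be hydrolysed and decarboxylated, and the dione must be dehydrogenated to a resorcinol beside an electron-rich ring. Three stereocentres are made only to be erased. A1 is a doubly activated ene-dione that can take nucleophiles at either alkene carbon and can oligomerise. Ring A arrives as a trimethyl ether and needs a chelation-controlled cleavage of one ortho methyl ether. After all this the sequence reaches only triol 17 and still needs steps 10 and 11.
- Comparison: Alternative 1 is stronger on material cost, and its ring A pattern cannot come out as a regioisomer mixture. The chosen strategy offers in its place both rings bought with their oxygen patterns installed, a convergent union, a ring A hydroxyl released without dealkylation, and no late oxidation-level correction on ring B.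

**Alternative 2:** Both aryl–carbonyl bonds are cut.

- Disconnection: ring A as iodide A4, ring B as the chromen-5-yl boronate A5 (taken as its pinacol ester), and the carbonyl carbon from carbon monoxide A6.
- Forward key step: palladium-catalysed carbonylative Suzuki coupling, by oxidative addition into A4, insertion of A6, transmetalation with A5 and reductive elimination to diaryl ketone A7. No ring is formed.
- For: it is the most convergent plan. The chromene is complete before the union and only the removal of two acetals follows. On step count and convergence it is at least as strong as the chosen route.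
- Against: the aroyl–palladium intermediate sits between two ortho oxygens on an electron-rich ring. Insertion of A6 is reversible there, so decarbonylation to the direct biaryl and protodeboronation of the ortho-substituted boronate compete. The pyran-fusion problem is not avoided but moved into the synthesis of A5, where a 5-halochromene has to be closed with only a halogen to steer the rearrangement. A pressurised toxic gas is needed.
- Comparison: the chosen strategy forms the crowded bond at an aryne carbon without a metal and keeps the acyl group in place to steer the chromene closure. It pays for this with more steps.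

**Alternative 3:** Ring B is built by cycloaddition.

- Disconnection: ring B bonds C5–C6 and C4a–C8a are cut, leading to the 1-methoxy-1,3-bis(silyloxy)diene A8 (silyl groups taken as trimethylsilyl) and ynal A9, which carries ring A on a silyl-protected carbinol carbon.
- Forward key step: thermal Diels–Alder reaction in which the formyl group polarises the alkyne, so the nucleophilic diene terminus bonds to the carbinol-bearing alkyne carbon. Loss of the methoxy and silyl groups on mild acid work-up aromatises the adduct to salicylaldehyde A10.
- For: the substitution of ring B is fixed by construction. The formyl carbon, the future pyran C4, ends up on the carbon between a hydroxyl and the carbinol-bearing carbon. That is exactly the fusion site the chosen route must obtain from a Claisen rearrangement, and on this point Alternative 3 is stronger.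
- Against: it is long. A9 takes several steps from a ring A aldehyde and A8 is moisture-sensitive. After A10 the aldehyde must be extended by three carbons and closed to the dimethylpyran while two free phenols are present. The carbinol must then be unmasked and oxidised and the acetal removed. The carbinol stereocentre serves no purpose.
- Comparison: the chosen strategy is shorter and convergent and takes both rings from commercial arenes. In its end-game the electronic preferences of the substrate point to the required carbon, though they do not guarantee it.

Key step: step 7

## Route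

**Step 1**
Reactants: 1 3,5-dimethoxyphenol
Product: 2 3,5-dimethoxyphenyl propan-2-ylcarbamate
Conditions: i-PrNCO, Et3N (cat.), CH2Cl2, rt
Reagents that add atoms: isopropyl isocyanate, CC(C)N=C=O
Why: Base-catalysed addition of the phenol to the isocyanate (carbamoylation) gives an N–H aryl carbamate. This group is a strong ortho-director on oxygen and, because of its N–H, can later be removed under mild base.

**Step 2**
Reactants: 2 3,5-dimethoxyphenyl propan-2-ylcarbamate
Product: 6 3,5-dimethoxy-2-(trimethylsilyl)phenyl propan-2-ylcarbamate, via N-silyl carbamate 3 (not isolated), via aryllithium 4 (not isolated), via N-silyl C-silyl carbamate 5 (not isolated)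
Conditions: TBSOTf, TMEDA, Et2O, 0 °C to rt; n-BuLi, TMEDA, −78 °C; TMSCl, −78 °C to rt; dilute aq NaHSO4
Reagents that add atoms: chlorotrimethylsilane, C[Si](C)(C)Cl
Why: In-situ N-silylation masks the N–H, and the carbamate then directs ortho-lithiation (directed ortho-metalation) to the carbon between itself and a methoxyl; both such carbons are equivalent, and the carbon between the two methoxyls is served only by the weaker directors. TMSCl traps the aryllithium at −78 °C before an anionic ortho-Fries shift can set in, and the labile N–Si bond is lost on mild acidic work-up.

**Step 3**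
Reactants: 6 3,5-dimethoxy-2-(trimethylsilyl)phenyl propan-2-ylcarbamate
Product: 8 3,5-dimethoxy-2-(trimethylsilyl)phenyl trifluoromethanesulfonate, via silylphenol 7 (not isolated)
Conditions: DBU, Et2NH, MeCN, 40 °C; then PhNTf2, rt
Reagents that add atoms: N-phenylbis(trifluoromethanesulfonimide), O=S(=O)(N(c1ccccc1)S(=O)(=O)C(F)(F)F)C(F)(F)F
Why: DBU removes the carbamate N–H and the anion fragments (E1cB) to the phenoxide and isopropyl isocyanate, which Et2NH scavenges as a urea. The phenoxide is triflated in the same pot by PhNTf2 under conditions that leave the aryl–silicon bond alone.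

**Step 4**
Reactants: 9 3,5-dihydroxybenzaldehyde
Product: 10 3,5-bis(methoxymethoxy)benzaldehyde
Conditions: MOMCl, i-Pr2NEt, CH2Cl2, 0 °C to rt
Reagents that add atoms: chloromethyl methyl ether, COCCl
Why: Williamson-type O-alkylation protects both phenols as acetals. These are stable to the hydroxylamine, NCS, fluoride and molybdenum carbonyl used later, and the aqueous acid of step 9 removes them.

**Step 5**
Reactants: 10 3,5-bis(methoxymethoxy)benzaldehyde
Product: 11 (E)-3,5-bis(methoxymethoxy)benzaldehyde oxime
Conditions: NH2OH·HCl, NaOAc, EtOH/H2O, rt
Reagents that add atoms: hydroxylamine hydrochloride, NO.Cl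
Why: Condensation of the aldehyde with hydroxylamine under acetate buffering (oxime formation) leaves the acid-labile acetals intact. The E isomer is expected as the more stable one.

**Step 6**
Reactants: 11 (E)-3,5-bis(methoxymethoxy)benzaldehyde oxime
Product: 12 (Z)-N-hydroxy-3,5-bis(methoxymethoxy)benzenecarboximidoyl chloride
Conditions: NCS, DMF, 0 °C to rt
Reagents that add atoms: N-chlorosuccinimide, O=C1CCC(=O)N1Cl
Why: NCS chlorinates the aldoxime at carbon to give the hydroximoyl chloride, the standard nitrile oxide precursor. One equivalent of reagent at or below room temperature should keep chlorination of the alkoxy-activated ring in check.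

**Step 7**
Reactants: 8 3,5-dimethoxy-2-(trimethylsilyl)phenyl trifluoromethanesulfonate; 12 (Z)-N-hydroxy-3,5-bis(methoxymethoxy)benzenecarboximidoyl chloride
Product: 15 3-[3,5-bis(methoxymethoxy)phenyl]-4,6-dimethoxy-1,2-benzoxazole, via 3,5-dimethoxybenzyne 13 (not isolated), via nitrile oxide 14 (not isolated)
Conditions: CsF, MeCN, rt, 12 added slowly by syringe pump to 8 (excess) and CsF
Reagents that add atoms: none
Why: CsF has two roles: fluoride attacks the silicon of 8 and the resulting aryl anion expels triflate to give aryne 13, and as a base it removes HCl from 12 to give nitrile oxide 14. The two combine in a concerted but asynchronous 1,3-dipolar [3+2] cycloaddition, the known aryne–nitrile oxide route to 1,2-benzisoxazoles. The isoxazole ring is closed by this intermolecular annulation onto the aryne triple bond, which forms both the C3–C3a and the O1–C7a bond in one event; no stereocentre is formed. The step needs regioselectivity, with oxygen going to the former triflate carbon and carbon to the former silyl carbon beside the methoxyl. The methoxyl next to the triple bond distorts the aryne so that the remote carbon is flatter and more electrophilic, and negative charge building at the near carbon is stabilised inductively; the oxygen end of the dipole, which has the larger HOMO coefficient, should therefore lead bond formation at the remote carbon. The second methoxyl lies para to the near carbon and acts only weakly on the in-plane orbitals, so it should not reverse this, although a minor regioisomer may have to be separated because a concerted addition senses the distortion less than an ionic one. The crowded ring A carbon reacts as part of a triple bond, with the aryl group of the dipole pointing away, so the two flanking substituents cost little. Slow addition of 12 keeps 14 dilute so that capture by the aryne outruns dimerisation to the furoxan, and the acetals and methyl ethers are inert to CsF in MeCN.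

**Step 8**
Reactants: 15 3-[3,5-bis(methoxymethoxy)phenyl]-4,6-dimethoxy-1,2-benzoxazole
Product: 16 2-{[3,5-bis(methoxymethoxy)phenyl]carbonimidoyl}-3,5-dimethoxyphenol
Conditions: Mo(CO)6, MeCN/H2O, reflux
Reagents that add atoms: none
Why: Zerovalent molybdenum from Mo(CO)6 inserts into the weak N–O bond and water supplies the two hydrogens (reductive N–O cleavage of isoxazoles), giving the ortho-hydroxyaryl N–H ketimine, which its O–H···N hydrogen bond stabilises. No alkene or benzyl group is present, the ethers are inert, and any ketone formed by early hydrolysis is simply carried into step 9.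

**Step 9**
Reactants: 16 2-{[3,5-bis(methoxymethoxy)phenyl]carbonimidoyl}-3,5-dimethoxyphenol
Product: 17 (3,5-dihydroxyphenyl)(2-hydroxy-4,6-dimethoxyphenyl)methanone
Conditions: 2 M aq HCl, THF, 60 °C
Reagents that add atoms: water, O
Why: Aqueous acid hydrolyses the protonated ketimine to the ketone and cleaves both acetals in the same operation (imine hydrolysis and acetal cleavage). Aryl methyl ethers are stable to dilute HCl.

**Step 10**
Reactants: 17 (3,5-dihydroxyphenyl)(2-hydroxy-4,6-dimethoxyphenyl)methanone; 18 3-chloro-3-methylbut-1-yne
Product: 19 (2-hydroxy-4,6-dimethoxyphenyl)[3-hydroxy-5-(2-methylbut-3-yn-2-yloxy)phenyl]methanone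
Conditions: CuCl2·2H2O (cat.), DBU, MeCN, 0 °C to rt, 18 as limiting reagent
Reagents that add atoms: none
Why: Copper-catalysed propargylic substitution: the copper acetylide of 18 loses chloride to an electrophilic allenylidene, which a phenoxide captures at the tertiary carbon to give the aryl 1,1-dimethylpropargyl ether. The two ring B hydroxyls are equivalent, so this is a statistical mono-alkylation run to partial conversion with recovery of 17. The ring A hydroxyl is hydrogen-bonded to the ketone and flanked by the aroyl group, so it should not compete.

**Step 11**
Reactants: 19 (2-hydroxy-4,6-dimethoxyphenyl)[3-hydroxy-5-(2-methylbut-3-yn-2-yloxy)phenyl]methanone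
Product: 21 (2-hydroxy-4,6-dimethoxyphenyl)(7-hydroxy-2,2-dimethyl-2H-chromen-5-yl)methanone, via allenylphenol 20 (not isolated)
Conditions: PhNEt2, 150 °C
Reagents that add atoms: none
Why: Aryl propargyl ether Claisen rearrangement: a [3,3] shift to an ortho carbon, enolisation to allenylphenol 20, a 1,5-hydrogen shift to an ortho-quinone methide and oxa-6π electrocyclisation close the 2H-pyran. The required ortho carbon is the one next to the ketone, which is para to the free hydroxyl (donors favour migration para to themselves) and ortho to the acyl group (meta acceptors draw the migration toward themselves). The carbon between the two oxygens has neither effect in its favour.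

## Compound list

1 | 3,5-dimethoxyphenol | COc1cc(O)cc(OC)c1 | starting material
2 | 3,5-dimethoxyphenyl propan-2-ylcarbamate | COc1cc(OC)cc(OC(=O)NC(C)C)c1 | intermediate
3 | 3,5-dimethoxyphenyl [tert-butyl(dimethyl)silyl](propan-2-yl)carbamate | COc1cc(OC)cc(OC(=O)N(C(C)C)[Si](C)(C)C(C)(C)C)c1 | intermediate
4 | [2-({[tert-butyl(dimethyl)silyl](propan-2-yl)carbamoyl}oxy)-4,6-dimethoxyphenyl]lithium | [Li]c1c(OC)cc(OC)cc1OC(=O)N(C(C)C)[Si](C)(C)C(C)(C)C | intermediate
5 | 3,5-dimethoxy-2-(trimethylsilyl)phenyl [tert-butyl(dimethyl)silyl](propan-2-yl)carbamate | COc1cc(OC)c([Si](C)(C)C)c(OC(=O)N(C(C)C)[Si](C)(C)C(C)(C)C)c1 | intermediate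
6 | 3,5-dimethoxy-2-(trimethylsilyl)phenyl propan-2-ylcarbamate | COc1cc(OC)c([Si](C)(C)C)c(OC(=O)NC(C)C)c1 | intermediate
7 | 3,5-dimethoxy-2-(trimethylsilyl)phenol | COc1cc(OC)c([Si](C)(C)C)c(O)c1 | intermediate
8 | 3,5-dimethoxy-2-(trimethylsilyl)phenyl trifluoromethanesulfonate | COc1cc(OC)c([Si](C)(C)C)c(OS(=O)(=O)C(F)(F)F)c1 | intermediate
9 | 3,5-dihydroxybenzaldehyde | O=Cc1cc(O)cc(O)c1 | starting material
10 | 3,5-bis(methoxymethoxy)benzaldehyde | COCOc1cc(OCOC)cc(C=O)c1 | intermediate
11 | (E)-3,5-bis(methoxymethoxy)benzaldehyde oxime | O/N=C/c1cc(OCOC)cc(OCOC)c1 | intermediate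
12 | (Z)-N-hydroxy-3,5-bis(methoxymethoxy)benzenecarboximidoyl chloride | O/N=C(\Cl)c1cc(OCOC)cc(OCOC)c1 | intermediate
13 | 3,5-dimethoxybenzyne (1,2-didehydro-3,5-dimethoxybenzene) | COC1=CC(OC)=CC#C1 | intermediate
14 | 3,5-bis(methoxymethoxy)benzonitrile oxide | COCOc1cc(OCOC)cc(C#[N+][O-])c1 | intermediate
15 | 3-[3,5-bis(methoxymethoxy)phenyl]-4,6-dimethoxy-1,2-benzoxazole | COCOc1cc(OCOC)cc(c1)-c1noc2cc(OC)cc(OC)c12 | intermediate
16 | 2-{[3,5-bis(methoxymethoxy)phenyl]carbonimidoyl}-3,5-dimethoxyphenol | COCOc1cc(OCOC)cc(C(=N)c2c(O)cc(OC)cc2OC)c1 | intermediate
17 | (3,5-dihydroxyphenyl)(2-hydroxy-4,6-dimethoxyphenyl)methanone | COc1cc(O)c(C(=O)c2cc(O)cc(O)c2)c(OC)c1 | intermediate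
18 | 3-chloro-3-methylbut-1-yne | CC(C)(Cl)C#C | starting material
19 | (2-hydroxy-4,6-dimethoxyphenyl)[3-hydroxy-5-(2-methylbut-3-yn-2-yloxy)phenyl]methanone | COc1cc(O)c(C(=O)c2cc(O)cc(OC(C)(C)C#C)c2)c(OC)c1 | intermediate
20 | [3,5-dihydroxy-2-(3-methylbuta-1,2-dien-1-yl)phenyl](2-hydroxy-4,6-dimethoxyphenyl)methanone | COc1cc(O)c(C(=O)c2cc(O)cc(O)c2C=C=C(C)C)c(OC)c1 | intermediate
21 | (2-hydroxy-4,6-dimethoxyphenyl)(7-hydroxy-2,2-dimethyl-2H-chromen-5-yl)methanone | COc1cc(O)c(C(=O)c2cc(O)cc3c2C=CC(C)(C)O3)c(OC)c1 | target

## Step count and least certain steps

Total step count: 11.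
Longest linear sequence: 8 steps (steps 1, 2, 3, 7, 8, 9, 10 and 11 from 1; the branch from 9 through steps 4, 5, 6 and then 7 to 11 is equally long).

**Step 7 (key step).** The most likely failure is erosion of regioselectivity. A concerted dipolar addition transmits the aryne distortion less fully than an ionic addition does, and the carbon end of the dipole has to bond beside a methoxyl. Dimerisation of the nitrile oxide before it meets the aryne is the second risk.

The fallback dispenses with the aryne and sets out from aldehyde 10. 1,3,5-Trimethoxybenzene (COc1cc(OC)cc(OC)c1), whose three ring positions are equivalent, is lithiated with n-BuLi in THF at 0 °C and added to 10 at −78 °C. This should give rac-[3,5-bis(methoxymethoxy)phenyl](2,4,6-trimethoxyphenyl)methanol F1. MnO2 in CH2Cl2 should oxidise this doubly benzylic alcohol to [3,5-bis(methoxymethoxy)phenyl](2,4,6-trimethoxyphenyl)methanone F2. BCl3 in CH2Cl2 at −78 to 0 °C is then expected to remove one of the two equivalent methyl ethers ortho to the carbonyl through the boron chelate, together with both acetals. The fallback returns to the route at triol 17.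

**Step 11.** The [3,3] shift may be misdirected onto the ring B carbon between the two oxygens. The aroyl group is twisted out of the plane of ring B, so it shields the wanted carbon and loses part of its conjugative pull.

The fallback sets out from 19 and adds a steric control element. TIPSCl and imidazole in DMF should silylate only the ring B hydroxyl, since the chelated ring A hydroxyl is inert. This would give (2-hydroxy-4,6-dimethoxyphenyl){3-(2-methylbut-3-yn-2-yloxy)-5-[tri(propan-2-yl)silyloxy]phenyl}methanone F3. The bulky silyl ether buttresses the competing carbon and keeps the oxygen a para-directing donor. Heating in PhNEt2 should then give (2-hydroxy-4,6-dimethoxyphenyl){2,2-dimethyl-7-[tri(propan-2-yl)silyloxy]-2H-chromen-5-yl}methanone F4. TBAF in THF removes the silyl group, and the fallback returns to the route at 21.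

**Step 10.** Over-alkylation to the bis-ether is the main risk. The first etherification does not deactivate the second ring B hydroxyl, and the bis-ether is lost material.

The fallback sets out from benzisoxazole 15 and places the statistical event where every by-product can be recycled.

- Partial hydrolysis with dilute aqueous HCl in THF at room temperature, stopped early, should give 3-(4,6-dimethoxy-1,2-benzoxazol-3-yl)-5-(methoxymethoxy)phenol F5. Unchanged 15 is reused, and doubly deprotected material is returned to 15 with MOMCl.
- F5 has a single free hydroxyl, so etherification with 18 under the conditions of step 10 can be driven to completion. It should give 4,6-dimethoxy-3-[3-(methoxymethoxy)-5-(2-methylbut-3-yn-2-yloxy)phenyl]-1,2-benzoxazole F6.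
- Heating in PhNEt2 should give 4,6-dimethoxy-3-[7-(methoxymethoxy)-2,2-dimethyl-2H-chromen-5-yl]-1,2-benzoxazole F7, with the heteroaryl acceptor and the acetal oxygen steering as the acyl group and hydroxyl do in 19.
- Mo(CO)6 in MeCN/H2O, which leaves alkenes alone, should give 2-{imino[7-(methoxymethoxy)-2,2-dimethyl-2H-chromen-5-yl]methyl}-3,5-dimethoxyphenol F8.
- Aqueous HCl in THF hydrolyses the imine and the last acetal, and the fallback returns to the route at 21.

**Step 6.** Electrophilic chlorination of ring B may compete with chlorination of the oxime carbon, because each free ring position is ortho or para to two alkoxy groups.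

The fallback sets out from aldehyde 9 and deactivates the ring with acyl groups.

- PivCl and Et3N should give 5-formyl-1,3-phenylene bis(2,2-dimethylpropanoate) F9.
- Hydroxylamine under the conditions of step 5 should give the oxime 5-[(E)-(hydroxyimino)methyl]-1,3-phenylene bis(2,2-dimethylpropanoate) F10.
- NCS in DMF should give 5-[(Z)-chloro(hydroxyimino)methyl]-1,3-phenylene bis(2,2-dimethylpropanoate) F11, the acyloxy groups now keeping the ring out of the reaction.
- Cycloaddition with 8 under the conditions of step 7 should give 5-(4,6-dimethoxy-1,2-benzoxazol-3-yl)-1,3-phenylene bis(2,2-dimethylpropanoate) F12.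
- LiOH in MeOH/H2O should cleave both esters to 5-(4,6-dimethoxy-1,2-benzoxazol-3-yl)benzene-1,3-diol F13; a 3-substituted benzisoxazole tolerates this base.
- MOMCl and i-Pr2NEt bring the material back to the route at 15.

## Further compounds

F1 | step 7 | rac-[3,5-bis(methoxymethoxy)phenyl](2,4,6-trimethoxyphenyl)methanol | COCOc1cc(OCOC)cc(C(O)c2c(OC)cc(OC)cc2OC)c1
F2 | step 7 | [3,5-bis(methoxymethoxy)phenyl](2,4,6-trimethoxyphenyl)methanone | COCOc1cc(OCOC)cc(C(=O)c2c(OC)cc(OC)cc2OC)c1
F3 | step 11 | (2-hydroxy-4,6-dimethoxyphenyl){3-(2-methylbut-3-yn-2-yloxy)-5-[tri(propan-2-yl)silyloxy]phenyl}methanone | COc1cc(O)c(C(=O)c2cc(O[Si](C(C)C)(C(C)C)C(C)C)cc(OC(C)(C)C#C)c2)c(OC)c1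
F4 | step 11 | (2-hydroxy-4,6-dimethoxyphenyl){2,2-dimethyl-7-[tri(propan-2-yl)silyloxy]-2H-chromen-5-yl}methanone | COc1cc(O)c(C(=O)c2cc(O[Si](C(C)C)(C(C)C)C(C)C)cc3c2C=CC(C)(C)O3)c(OC)c1
F5 | step 10 | 3-(4,6-dimethoxy-1,2-benzoxazol-3-yl)-5-(methoxymethoxy)phenol | COCOc1cc(O)cc(c1)-c1noc2cc(OC)cc(OC)c12
F6 | step 10 | 4,6-dimethoxy-3-[3-(methoxymethoxy)-5-(2-methylbut-3-yn-2-yloxy)phenyl]-1,2-benzoxazole | COCOc1cc(OC(C)(C)C#C)cc(c1)-c1noc2cc(OC)cc(OC)c12
F7 | step 10 | 4,6-dimethoxy-3-[7-(methoxymethoxy)-2,2-dimethyl-2H-chromen-5-yl]-1,2-benzoxazole | COCOc1cc(-c2noc3cc(OC)cc(OC)c23)c2C=CC(C)(C)Oc2c1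
F8 | step 10 | 2-{imino[7-(methoxymethoxy)-2,2-dimethyl-2H-chromen-5-yl]methyl}-3,5-dimethoxyphenol | COCOc1cc(C(=N)c2c(O)cc(OC)cc2OC)c2C=CC(C)(C)Oc2c1
F9 | step 6 | 5-formyl-1,3-phenylene bis(2,2-dimethylpropanoate) | CC(C)(C)C(=O)Oc1cc(C=O)cc(OC(=O)C(C)(C)C)c1
F10 | step 6 | 5-[(E)-(hydroxyimino)methyl]-1,3-phenylene bis(2,2-dimethylpropanoate) | CC(C)(C)C(=O)Oc1cc(/C=N/O)cc(OC(=O)C(C)(C)C)c1
F11 | step 6 | 5-[(Z)-chloro(hydroxyimino)methyl]-1,3-phenylene bis(2,2-dimethylpropanoate) | CC(C)(C)C(=O)Oc1cc(/C(Cl)=N/O)cc(OC(=O)C(C)(C)C)c1
F12 | step 6 | 5-(4,6-dimethoxy-1,2-benzoxazol-3-yl)-1,3-phenylene bis(2,2-dimethylpropanoate) | CC(C)(C)C(=O)Oc1cc(OC(=O)C(C)(C)C)cc(c1)-c1noc2cc(OC)cc(OC)c12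
F13 | step 6 | 5-(4,6-dimethoxy-1,2-benzoxazol-3-yl)benzene-1,3-diol | Oc1cc(O)cc(c1)-c1noc2cc(OC)cc(OC)c12
A1 | alternative 1 | methyl 2-acetyl-4-oxo-4-(2,4,6-trimethoxyphenyl)but-2-enoate (alkene geometry not defined) | COC(=O)C(C(C)=O)=CC(=O)c1c(OC)cc(OC)cc1OC
A2 | alternative 1 | dimethyl propanedioate | COC(=O)CC(=O)OC
A3 | alternative 1 | dimethyl 4,6-dioxo-2-(2,4,6-trimethoxybenzoyl)cyclohexane-1,3-dicarboxylate (stereoisomer and enol mixture) | COC(=O)C1C(=O)CC(=O)C(C(=O)OC)C1C(=O)c1c(OC)cc(OC)cc1OC
A4 | alternative 2 | 2-iodo-1,5-dimethoxy-3-(methoxymethoxy)benzene | COCOc1cc(OC)cc(OC)c1I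
A5 | alternative 2 | 2-[7-(methoxymethoxy)-2,2-dimethyl-2H-chromen-5-yl]-4,4,5,5-tetramethyl-1,3,2-dioxaborolane | COCOc1cc(B2OC(C)(C)C(C)(C)O2)c2C=CC(C)(C)Oc2c1
A6 | alternative 2 | carbon monoxide | [C-]#[O+]
A7 | alternative 2 | [2,4-dimethoxy-6-(methoxymethoxy)phenyl][7-(methoxymethoxy)-2,2-dimethyl-2H-chromen-5-yl]methanone | COCOc1cc(OC)cc(OC)c1C(=O)c1cc(OCOC)cc2OC(C)(C)C=Cc12
A8 | alternative 3 | 1-methoxy-1,3-bis(trimethylsilyloxy)buta-1,3-diene (alkene geometry not defined) | COC(O[Si](C)(C)C)=CC(=C)O[Si](C)(C)C
A9 | alternative 3 | rac-4-{[tert-butyl(dimethyl)silyl]oxy}-4-[2,4-dimethoxy-6-(methoxymethoxy)phenyl]but-2-ynal | COCOc1cc(OC)cc(OC)c1C(O[Si](C)(C)C(C)(C)C)C#CC=O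
A10 | alternative 3 | rac-2-[{[tert-butyl(dimethyl)silyl]oxy}[2,4-dimethoxy-6-(methoxymethoxy)phenyl]methyl]-4,6-dihydroxybenzaldehyde | COCOc1cc(OC)cc(OC)c1C(O[Si](C)(C)C(C)(C)C)c1cc(O)cc(O)c1C=O
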